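**Strategy.** Everything rests on disconnecting the cyclohexene between its carbinol carbon (CH–O) and the adjacent allylic ring CH2. That bond is made by an alkoxide-accelerated 1,3-shift of a 2-vinylcyclobutanol: the strained four-membered ring opens at the carbinol–C(CH3)(vinyl) bond and recloses on the vinyl terminus, giving in one operation the six-membered ring, its C=C(CH3) bond and the carbinol stereocentre. The feature exploited is the homoallylic array CH(O)–CH2–CH=C(CH3) of the cyclohexene, flanked by the gem-dimethyl carbon that keeps the transient aldehyde non-enolisable. The precursor, a 3-(benzyloxymethyl)-2-ethenyl-2,4,4-trimethylcyclobutanol, comes from an auxiliary-controlled keteniminium–alkene [2+2] cycloaddition, aldol condensation, deconjugative methylation and reduction.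

Key step: step 6

Assumption: one enantiomer of the auxiliary is taken to direct the cycloaddition of step 2 to the (S)-ketone; the sense of induction for this alkene is not established, and that enantiomer is chosen by trial.

Remark: the ring CH that carries the CH2O group keeps its spatial arrangement from compound 7 to the target; its descriptor alternates between S and R only because the priorities of its ring neighbours change.

Step 1
Reactants: 1 2-methylpropanoyl chloride (isobutyryl chloride); 2 trans-2,5-dimethylpyrrolidine of the hand that gives the (S)-ketone in step 2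
Product: 3 1-(trans-2,5-dimethylpyrrolidin-1-yl)-2-methylpropan-1-one
Conditions: NaOH (aq), CH2Cl2, 0 °C → rt
Reagents that add atoms: none
Why: Schotten–Baumann N-acylation of the secondary amine by the acid chloride should give the hindered tertiary amide without touching the two auxiliary stereocentres.

Step 2
Reactants: 3 1-(trans-2,5-dimethylpyrrolidin-1-yl)-2-methylpropan-1-one; 4 allyl benzyl ether
Product: 7 (3S)-3-[(benzyloxy)methyl]-2,2-dimethylcyclobutan-1-one, via keteniminium triflate 5 (not isolated), via cyclobutaniminium triflate 6 (not isolated)
Conditions: Tf2O, 2,4,6-collidine, ClCH2CH2Cl, 0 °C → 80 °C; then H2O, NaHCO3, rt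
Reagents that add atoms: water, O
Why: Keteniminium–alkene [2+2] cycloaddition: Tf2O and collidine turn 3 into the tetrasubstituted keteniminium salt 5, whose central carbon is attacked by the terminal CH2 of 4 while the CMe2 carbon closes onto the internal alkene carbon (the better cation-stabilising site), and the C2-symmetric auxiliary of the appropriate hand is expected to bias the face on which this ring-closing bond forms so that the ring CH is set as (S) before hydrolysis of iminium 6 releases the ketone.

Step 3
Reactants: 7 (3S)-3-[(benzyloxy)methyl]-2,2-dimethylcyclobutan-1-one; 8 acetaldehyde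
Product: 12 (3R,4E)-3-[(benzyloxy)methyl]-4-ethylidene-2,2-dimethylcyclobutan-1-one, via lithium enolate 9 (not isolated), via lithium aldolate 10 (not isolated), via aldol mesylate 11 (not isolated)
Conditions: LiN(i-Pr)2, THF, −78 °C; CH3CHO; MsCl, −78 → 0 °C; DBU, 0 °C → rt
Reagents that add atoms: none
Why: Directed aldol condensation: the only enolisable position (the ring CH2, the other α-carbon being quaternary) gives enolate 9, which adds to acetaldehyde, and mesylation followed by base-induced E1cB elimination of 11 should give the exocyclic enone (either double-bond isomer serves in step 4), the ring CH stereocentre being neither α to the carbonyl nor otherwise acidic.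

Step 4
Reactants: 12 (3R,4E)-3-[(benzyloxy)methyl]-4-ethylidene-2,2-dimethylcyclobutan-1-one
Product: 14 (2R,3R)-3-[(benzyloxy)methyl]-2-ethenyl-2,4,4-trimethylcyclobutan-1-one, via potassium dienolate 13 (not isolated)
Conditions: KN(SiMe3)2, THF, −78 °C; MeI, −78 → 0 °C
Reagents that add atoms: iodomethane, CI
Why: Deconjugative α-alkylation: the γ-hydrogens of the ethylidene methyl are the only acidic ones, and the extended enolate 13 should react with MeI at its α-carbon (kinetic α-selectivity of dienolates) to give the methyl/vinyl quaternary carbon, methyl entering anti to the neighbouring benzyloxymethyl group, although the configuration of this carbon is irrelevant because it becomes sp2 in step 6.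

Step 5
Reactants: 14 (2R,3R)-3-[(benzyloxy)methyl]-2-ethenyl-2,4,4-trimethylcyclobutan-1-one
Product: 15 (1S,2R,3R)-3-[(benzyloxy)methyl]-2-ethenyl-2,4,4-trimethylcyclobutan-1-ol
Conditions: NaBH4, MeOH, −20 → 0 °C
Reagents that add atoms: none
Why: Borohydride reduction of the strained, non-enolisable cyclobutanone should be fast and is expected to deliver hydride anti to the benzyloxymethyl group, but either carbinol epimer is usable because this centre is erased and reset in step 6.

Step 6
Reactants: 15 (1S,2R,3R)-3-[(benzyloxy)methyl]-2-ethenyl-2,4,4-trimethylcyclobutan-1-ol (either carbinol epimer)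
Product: 18 (1R,5S)-5-[(benzyloxy)methyl]-4,6,6-trimethylcyclohex-3-en-1-ol, via potassium cyclobutanolate 16 (not isolated), via ring-opened allylpotassium aldehyde 17 (not isolated)
Conditions: KH, 18-crown-6, THF, 0 → 40 °C; then NH4Cl (aq)
Reagents that add atoms: none
Why: KH converts 15 into the potassium alkoxide 16, in which the bond between the carbinol carbon and the methyl/vinyl-bearing carbon is weakened by the oxyanion and by four-ring strain and breaks heterolytically to the aldehyde–allylpotassium pair 17; the carbonyl carbon is then attacked by the unsubstituted terminus of the allyl anion, which forms the new C–C bond and leaves the double bond between the former vinyl CH and the methyl-bearing carbon. The closest known reaction type is the alkoxide-accelerated 1,3-sigmatropic rearrangement of potassium 2-vinylcyclobutanolates to cyclohex-3-en-1-ols, a ring expansion by two carbons. The six-membered ring closes in a 6-exo-trig mode at the aldehyde carbon with the allyl unit becoming endocyclic; reclosure at the substituted allyl terminus only regenerates the strained four-membered alkoxide and is reversible, so the process should funnel to the cyclohexenolate. The new carbinol stereocentre is controlled by the ring CH that bears CH2OBn: in a chair-like closure this group should sit pseudo-equatorial and the carbonyl oxygen with its crown-complexed potassium equatorial, which would give the cis (1R,5S) alcohol; this preference is a conformational argument and not a secured outcome. Because the carbinol centre and the methyl/vinyl centre of 15 are erased on fragmentation, every diastereomer of 15 should converge. The step needs cleavage toward the allyl-stabilised carbanion only (the other α-carbon is the gem-dimethyl carbon and could give only a tertiary alkyl anion) and freedom from proton-transfer quenching, which the quaternary carbon next to the aldehyde secures.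

Step 7
Reactants: 18 (1R,5S)-5-[(benzyloxy)methyl]-4,6,6-trimethylcyclohex-3-en-1-ol
Product: 19 (1R,5S)-5-(hydroxymethyl)-4,6,6-trimethylcyclohex-3-en-1-ol
Conditions: lithium 4,4′-di-tert-butylbiphenylide, THF, −78 °C; then NH4Cl (aq)
Reagents that add atoms: none
Why: Electron-transfer (arene radical anion) cleavage of the benzyl ether should spare the isolated trisubstituted alkene and the alkoxide of the secondary alcohol and touches no stereocentre.

Step 8
Reactants: 19 (1R,5S)-5-(hydroxymethyl)-4,6,6-trimethylcyclohex-3-en-1-ol; 20 umbelliferone (7-hydroxy-2H-chromen-2-one)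
Product: 21 7-{[(1S,5R)-5-hydroxy-2,6,6-trimethylcyclohex-2-en-1-yl]methoxy}-2H-chromen-2-one
Conditions: PPh3, DIAD, THF, 0 °C → rt
Reagents that add atoms: none
Why: Mitsunobu etherification: the acidic phenol (pKa about 8) displaces the oxyphosphonium of the primary alcohol in an SN2 step, while the neopentylic secondary hydroxyl next to the quaternary carbon is too hindered to be activated or displaced, so both stereocentres are untouched.

Step 9
Reactants: 21 7-{[(1S,5R)-5-hydroxy-2,6,6-trimethylcyclohex-2-en-1-yl]methoxy}-2H-chromen-2-one; 22 (2R)-2-methylbutanoic acid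
Product: 23 (1R,5S)-4,6,6-trimethyl-5-{[(2-oxo-2H-chromen-7-yl)oxy]methyl}cyclohex-3-en-1-yl (2R)-2-methylbutanoate
Conditions: DCC, DMAP, CH2Cl2, 0 °C → rt
Reagents that add atoms: none
Why: Steglich esterification through the N-acylpyridinium of the acid acylates the hindered secondary hydroxyl at oxygen, so the carbinol configuration is retained, and the absence of strong base should keep the α-stereocentre of the (R)-acid intact.

**Compound list**

1 | 2-methylpropanoyl chloride (isobutyryl chloride) | CC(C)C(Cl)=O | starting material
2 | trans-2,5-dimethylpyrrolidine (one enantiomer; configuration of the auxiliary not encoded in the SMILES of 2, 3, 5 and 6) | CC1CCC(C)N1 | starting material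
3 | 1-(trans-2,5-dimethylpyrrolidin-1-yl)-2-methylpropan-1-one | CC(C)C(=O)N1C(C)CCC1C | intermediate
4 | allyl benzyl ether, [(prop-2-en-1-yloxy)methyl]benzene | C=CCOCc1ccccc1 | starting material
5 | trans-2,5-dimethyl-1-(2-methylprop-1-en-1-ylidene)pyrrolidin-1-ium trifluoromethanesulfonate (keteniminium triflate, not isolated) | CC(C)=C=[N+]1C(C)CCC1C.[O-]S(=O)(=O)C(F)(F)F | intermediate
6 | 1-{(3S)-3-[(benzyloxy)methyl]-2,2-dimethylcyclobutylidene}-trans-2,5-dimethylpyrrolidin-1-ium trifluoromethanesulfonate (cyclobutaniminium triflate, not isolated) | CC1CCC(C)[N+]1=C2C[C@H](COCc3ccccc3)C2(C)C.[O-]S(=O)(=O)C(F)(F)F | intermediate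
7 | (3S)-3-[(benzyloxy)methyl]-2,2-dimethylcyclobutan-1-one | O=C1C[C@H](COCc2ccccc2)C1(C)C | intermediate
8 | acetaldehyde | CC=O | starting material
9 | lithium (3S)-3-[(benzyloxy)methyl]-4,4-dimethylcyclobut-1-en-1-olate (lithium enolate, not isolated) | [Li+].[O-]C1=C[C@H](COCc2ccccc2)C1(C)C | intermediate
10 | lithium 1-{(2S)-2-[(benzyloxy)methyl]-3,3-dimethyl-4-oxocyclobutyl}ethan-1-olate (lithium aldolate, mixture at the two new centres, not isolated) | O=C1C(C(C)[O-])[C@H](COCc2ccccc2)C1(C)C.[Li+] | intermediate
11 | 1-{(2S)-2-[(benzyloxy)methyl]-3,3-dimethyl-4-oxocyclobutyl}ethyl methanesulfonate (aldol mesylate, mixture at the two new centres, not isolated) | O=C1C(C(C)OS(C)(=O)=O)[C@H](COCc2ccccc2)C1(C)C | intermediate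
12 | (3R,4E)-3-[(benzyloxy)methyl]-4-ethylidene-2,2-dimethylcyclobutan-1-one | O=C1/C(=C/C)[C@H](COCc2ccccc2)C1(C)C | intermediate
13 | potassium (3R)-3-[(benzyloxy)methyl]-2-ethenyl-4,4-dimethylcyclobut-1-en-1-olate (potassium dienolate, not isolated) | [K+].[O-]C1=C(C=C)[C@H](COCc2ccccc2)C1(C)C | intermediate
14 | (2R,3R)-3-[(benzyloxy)methyl]-2-ethenyl-2,4,4-trimethylcyclobutan-1-one (methyl trans to the benzyloxymethyl group) | O=C1[C@](C)(C=C)[C@H](COCc2ccccc2)C1(C)C | intermediate
15 | (1S,2R,3R)-3-[(benzyloxy)methyl]-2-ethenyl-2,4,4-trimethylcyclobutan-1-ol (expected major carbinol epimer) | O[C@@H]1[C@](C)(C=C)[C@H](COCc2ccccc2)C1(C)C | intermediate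
16 | potassium (1S,2R,3R)-3-[(benzyloxy)methyl]-2-ethenyl-2,4,4-trimethylcyclobutan-1-olate (not isolated) | [K+].[O-][C@@H]1[C@](C)(C=C)[C@H](COCc2ccccc2)C1(C)C | intermediate
17 | potassium salt of the (Z)-allyl anion of (3S)-3-[(benzyloxy)methyl]-2,2,4-trimethylhex-4-enal, deprotonated at C6 (ring-opened, not isolated) | [K+].O=CC(C)(C)[C@@H](COCc1ccccc1)/C(C)=C\[CH2-] | intermediate
18 | (1R,5S)-5-[(benzyloxy)methyl]-4,6,6-trimethylcyclohex-3-en-1-ol | O[C@@H]1CC=C(C)[C@H](COCc2ccccc2)C1(C)C | intermediate
19 | (1R,5S)-5-(hydroxymethyl)-4,6,6-trimethylcyclohex-3-en-1-ol | O[C@@H]1CC=C(C)[C@H](CO)C1(C)C | intermediate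
20 | umbelliferone (7-hydroxy-2H-chromen-2-one) | Oc1ccc2ccc(=O)oc2c1 | starting material
21 | 7-{[(1S,5R)-5-hydroxy-2,6,6-trimethylcyclohex-2-en-1-yl]methoxy}-2H-chromen-2-one | O[C@@H]1CC=C(C)[C@H](COc2ccc3ccc(=O)oc3c2)C1(C)C | intermediate
22 | (2R)-2-methylbutanoic acid | CC[C@@H](C)C(=O)O | starting material
23 | (1R,5S)-4,6,6-trimethyl-5-{[(2-oxo-2H-chromen-7-yl)oxy]methyl}cyclohex-3-en-1-yl (2R)-2-methylbutanoate | CC[C@@H](C)C(=O)O[C@@H]1CC=C(C)[C@H](COc2ccc3ccc(=O)oc3c2)C1(C)C | target

**Step count and risks**

Total step count: 9. Longest linear sequence: 9 steps (1 → 3 → 7 → 12 → 14 → 15 → 18 → 19 → 21 → 23).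

The three steps most likely to fail:

First, step 6. The recombination of the ring-opened pair may attack both faces of the aldehyde, so that the new carbinol centre forms without useful selectivity. The fallback moves the facial choice to a hydride addition. It sets out from 18 as obtained (mixture of carbinol epimers). Oxidation by Dess–Martin periodinane buffered by NaHCO3 (CH2Cl2, 0 °C) should give the β,γ-unsaturated ketone (5S)-5-[(benzyloxy)methyl]-4,6,6-trimethylcyclohex-3-en-1-one F1. NaBH4 in MeOH at −40 °C should then add hydride along the axial trajectory, on the face opposite to the benzyloxymethyl group, and give the equatorial, cis alcohol. The route is rejoined at 18.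

Second, step 2. The auxiliary may discriminate poorly between the two faces in the ring-closing bond formation, so that the ketone forms in low enantiomeric purity. The fallback replaces auxiliary control by resolution. It sets out from 4. Cycloaddition under the same activation but with commercial N,N-dimethylisobutyramide (CC(C)C(=O)N(C)C) should give racemic 3-[(benzyloxy)methyl]-2,2-dimethylcyclobutan-1-one F2. Ketalisation by (1R,2R)-1,2-diphenylethane-1,2-diol (TsOH, benzene, reflux, water separator) should give two diastereomeric spiroketals separable by chromatography. The ketal of the (S)-ketone, (2S,6R,7R)-2-[(benzyloxy)methyl]-1,1-dimethyl-6,7-diphenyl-5,8-dioxaspiro[3.4]octane F3, is hydrolysed (aq HCl, THF), and the route is rejoined at 7.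

Third, step 8. Displacement at the activated β-branched primary carbon next to the quaternary centre is slow, so the oxyphosphonium intermediate may be captured instead by the cis ring hydroxyl (closure of a five-membered cyclic ether) or by the reduced azodicarboxylate. The fallback forms the ether bond from the aryl side. It sets out from 19. Palladium-catalysed C–O coupling of the primary hydroxyl with commercial 7-bromocoumarin (O=c1ccc2ccc(Br)cc2o1; Pd2(dba)3, t-BuBrettPhos, Cs2CO3, toluene, 80 °C) should give the ether directly, because no carbon of 19 is turned into an electrophile and the hindered secondary hydroxyl couples far more slowly. The route is rejoined at 21; the fallback makes no new compound (F0).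

Further compounds
F1 | step 6 | (5S)-5-[(benzyloxy)methyl]-4,6,6-trimethylcyclohex-3-en-1-one | O=C1CC=C(C)[C@H](COCc2ccccc2)C1(C)C
F2 | step 2 | racemic 3-[(benzyloxy)methyl]-2,2-dimethylcyclobutan-1-one | O=C1CC(COCc2ccccc2)C1(C)C
F3 | step 2 | (2S,6R,7R)-2-[(benzyloxy)methyl]-1,1-dimethyl-6,7-diphenyl-5,8-dioxaspiro[3.4]octane | O1[C@H](c2ccccc2)[C@@H](c2ccccc2)OC13C[C@H](COCc2ccccc2)C3(C)C
F0 | step 8 | none | none
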